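**Retrosynthetic overview**
1. Ring A is closed last through C1–C2: the C9 silyl enol ether attacks a C5-bound ethoxy ynone (C5–C4(=O)–C3≡C2–OEt) under gold catalysis, and the C2 enol ether is then hydrolysed.
2. The C5 quaternary centre comes from dianion formylation of the ring B diketone followed by prenylation anti to the C7 prenyl group.
3. Ring B rests on one feature: C1 carries both the C9 ring ketone and the exocyclic 2-methylbutanoyl ketone, so C1–C9 of ring B (C1, C8, C7, C6, C5, C9) is the inner bond of a 1,3-diketone and is made by intramolecular Claisen condensation of an open-chain keto ester.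
4. The keto ester comes from an (R)-epichlorohydrin-derived 4-prenylbutyrolactone: two anti alkylations set C8 next to C7, the lactone carbonyl becomes C1 (iodide, lithiation, (R)-Weinreb amide) and the lactone CH2O becomes C6 (Wittig two-carbon extension).
5. Ring order: lactone template, then ring B (step 15), then ring A (step 20).

Key step: step 15

Remark: atoms are numbered C1 (acyl bridgehead), C2–C4 (enolised dione), C5 (prenyl bridgehead), C6, C7 (prenyl), C8 (methyl and 4-methylpent-3-enyl), C9 (bridging ketone); the C2/C4 enol tautomers of the target interconvert, so hydrolysis of the C2 ethyl enol ether is taken to give the compound drawn as the C4 enol.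

**Step 1**
Reactants: 1 (R)-epichlorohydrin; 2 diethyl malonate
Product: 3 ethyl (1S,5R)-2-oxo-3-oxabicyclo[3.1.0]hexane-1-carboxylate
Conditions: NaOEt (1.05 equiv), EtOH, 0 °C → reflux
Reagents that add atoms: none
Why: Malonate opens the epoxide at its CH2 end, the alkoxide re-closes to a new epoxide by displacing chloride, and the malonate carbanion then opens that epoxide in a 3-exo-tet cyclopropanation with inversion before lactonisation, so the (R) epoxide should be relayed to the (1S,5R) bicycle (malonate epoxide alkylation, cyclopropanation and lactonisation).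

**Step 2**
Reactants: 3 ethyl (1S,5R)-2-oxo-3-oxabicyclo[3.1.0]hexane-1-carboxylate; 4 2-methylprop-1-enylmagnesium bromide
Product: 5 ethyl (4R)-4-(3-methylbut-2-en-1-yl)-2-oxotetrahydrofuran-3-carboxylate (C3 epimers)
Conditions: 4 (1.5 equiv), CuI (10 mol%), THF, −40 → −20 °C; 1 M HCl
Reagents that add atoms: none
Why: Copper-catalysed homoconjugate addition of the alkenyl Grignard reagent to the doubly activated cyclopropane occurs at the unsubstituted ring CH2, so that CH2 plus the 2-methylpropenyl group become the prenyl chain and the ring stereocentre (later C7) is not touched.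

**Step 3**
Reactants: 5 ethyl (4R)-4-(3-methylbut-2-en-1-yl)-2-oxotetrahydrofuran-3-carboxylate
Product: 6 (4R)-4-(3-methylbut-2-en-1-yl)dihydrofuran-2(3H)-one
Conditions: LiCl (1.5 equiv), DMSO–H2O, 140 °C
Reagents that add atoms: none
Why: Krapcho dealkoxycarbonylation removes the ester of the malonate-type lactone under neutral conditions and leaves the C4 stereocentre and the trisubstituted alkene alone.

**Step 4**
Reactants: 6 (4R)-4-(3-methylbut-2-en-1-yl)dihydrofuran-2(3H)-one
Product: 7 (3R,4R)-3-methyl-4-(3-methylbut-2-en-1-yl)dihydrofuran-2(3H)-one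
Conditions: LiN(i-Pr)2 (1.05 equiv), THF, −78 °C; MeI (1.5 equiv), −78 °C
Reagents that add atoms: iodomethane, CI
Why: Enolate alkylation of a 4-substituted butyrolactone takes place on the face opposite the C4 substituent, so the trans lactone should predominate, and this centre is re-enolised in step 6 in any case.

**Step 5**
Reactants: 8 5-bromo-2-methylpent-2-ene
Product: 9 5-iodo-2-methylpent-2-ene
Conditions: NaI (3 equiv), acetone, reflux
Reagents that add atoms: sodium iodide, [Na+].[I-]
Why: Finkelstein exchange on a primary bromide is driven by precipitation of NaBr and gives the more reactive iodide needed for a hindered enolate alkylation.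

**Step 6**
Reactants: 7 (3R,4R)-3-methyl-4-(3-methylbut-2-en-1-yl)dihydrofuran-2(3H)-one; 9 5-iodo-2-methylpent-2-ene
Product: 10 (3R,4R)-3-methyl-3-(4-methylpent-3-en-1-yl)-4-(3-methylbut-2-en-1-yl)dihydrofuran-2(3H)-one
Conditions: LiN(i-Pr)2 (1.1 equiv), THF–DMPU, −78 °C; 9 (1.3 equiv), −78 → −20 °C
Reagents that add atoms: none
Why: The planar α-methyl lactone enolate is alkylated by the primary iodide anti to the neighbouring C4 prenyl group, which sets the quaternary centre (later C8) with methyl cis and the 4-methylpentenyl chain trans to prenyl (1,2-induction in butyrolactone enolate alkylation).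

**Step 7**
Reactants: 10 (3R,4R)-3-methyl-3-(4-methylpent-3-en-1-yl)-4-(3-methylbut-2-en-1-yl)dihydrofuran-2(3H)-one
Product: 11 (2R,3R)-2-methyl-2-(4-methylpent-3-en-1-yl)-3-(3-methylbut-2-en-1-yl)butane-1,4-diol
Conditions: LiAlH4 (1.5 equiv), THF, 0 °C → rt; H2O, aq. NaOH
Reagents that add atoms: none
Why: Hydride reduction of the lactone gives the 1,4-diol without affecting the isolated alkenes or the two stereocentres.

**Step 8**
Reactants: 11 (2R,3R)-2-methyl-2-(4-methylpent-3-en-1-yl)-3-(3-methylbut-2-en-1-yl)butane-1,4-diol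
Product: 12 (2R,3R)-4-[(tert-butyldiphenylsilyl)oxy]-2-methyl-2-(4-methylpent-3-en-1-yl)-3-(3-methylbut-2-en-1-yl)butan-1-ol
Conditions: t-BuPh2SiCl (1.05 equiv), imidazole (2 equiv), CH2Cl2, −20 → 0 °C
Reagents that add atoms: tert-butyl(chloro)diphenylsilane, CC(C)(C)[Si](Cl)(c1ccccc1)c1ccccc1
Why: The C4 hydroxyl (later C6) is on a CH2 next to a tertiary carbon whereas the C1 hydroxyl is neopentylic, so the bulky silyl chloride should react selectively at the less hindered alcohol.

**Step 9**
Reactants: 12 (2R,3R)-4-[(tert-butyldiphenylsilyl)oxy]-2-methyl-2-(4-methylpent-3-en-1-yl)-3-(3-methylbut-2-en-1-yl)butan-1-ol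
Product: 13 tert-butyl{[(2R,3R)-3-(iodomethyl)-3,7-dimethyl-2-(3-methylbut-2-en-1-yl)oct-6-en-1-yl]oxy}diphenylsilane
Conditions: I2 (1.5 equiv), PPh3 (1.5 equiv), imidazole (3 equiv), toluene, 80 °C
Reagents that add atoms: iodine, II
Why: Iodide displaces the alkoxyphosphonium group in an SN2 reaction that is slow at a neopentyl carbon but workable on heating, and the bulky, weakly basic silyl ether oxygen should not compete by closing a tetrahydrofuran (Appel-type iodination).

**Step 10**
Reactants: 14 (R)-2-methylbutanoic acid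
Product: 16 (R)-N-methoxy-N,2-dimethylbutanamide, via acyl imidazolide 15 (not isolated)
Conditions: 1,1'-carbonyldiimidazole (1.1 equiv), CH2Cl2, 0 °C → rt; MeNH(OMe)·HCl (1.2 equiv), rt
Reagents that add atoms: N,O-dimethylhydroxylamine hydrochloride, CNOC.Cl; 1,1'-carbonyldiimidazole, O=C(n1ccnc1)n1ccnc1 (imidazolyl group of 15 only)
Why: Activation as the acyl imidazolide and aminolysis by the hydroxylamine salt proceed without a ketene or strongly basic stage, so the α-stereocentre should be retained (Weinreb amide formation).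

**Step 11**
Reactants: 13 tert-butyl{[(2R,3R)-3-(iodomethyl)-3,7-dimethyl-2-(3-methylbut-2-en-1-yl)oct-6-en-1-yl]oxy}diphenylsilane; 16 (R)-N-methoxy-N,2-dimethylbutanamide
Product: 18 (3R,6S,7R)-8-[(tert-butyldiphenylsilyl)oxy]-3,6-dimethyl-6-(4-methylpent-3-en-1-yl)-7-(3-methylbut-2-en-1-yl)octan-4-one, via neopentyl organolithium 17 (not isolated)
Conditions: t-BuLi (2.1 equiv), Et2O–pentane, −78 °C; 16 (1.3 equiv), −78 → 0 °C; 1 M HCl
Reagents that add atoms: tert-butyllithium, [Li]C(C)(C)C (lithium of 17 only)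
Why: Iodine–lithium exchange on the primary iodide is fast at −78 °C, where cyclisation onto the trisubstituted alkenes is negligible, and the organolithium adds once to the Weinreb amide to give a stable chelate that releases the ketone only on work-up, so the (R) centre of the acyl chain is carried over unchanged (Weinreb ketone synthesis).

**Step 12**
Reactants: 18 (3R,6S,7R)-8-[(tert-butyldiphenylsilyl)oxy]-3,6-dimethyl-6-(4-methylpent-3-en-1-yl)-7-(3-methylbut-2-en-1-yl)octan-4-one
Product: 19 (3R,6S,7R)-8-hydroxy-3,6-dimethyl-6-(4-methylpent-3-en-1-yl)-7-(3-methylbut-2-en-1-yl)octan-4-one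
Conditions: HF·pyridine, THF–pyridine, 0 °C → rt
Reagents that add atoms: none
Why: Buffered fluoride cleaves the silyl ether without the basic conditions that could epimerise the α-branched ketone and without protonating the trisubstituted alkenes.

**Step 13**
Reactants: 19 (3R,6S,7R)-8-hydroxy-3,6-dimethyl-6-(4-methylpent-3-en-1-yl)-7-(3-methylbut-2-en-1-yl)octan-4-one
Product: 21 methyl (2E,4S,5S,8R)-5,8-dimethyl-5-(4-methylpent-3-en-1-yl)-4-(3-methylbut-2-en-1-yl)-7-oxodec-2-enoate, via keto aldehyde 20 (not isolated)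
Conditions: Dess–Martin periodinane (1.3 equiv), CH2Cl2, 0 °C → rt; Ph3P=CHCO2Me (1.5 equiv), rt
Reagents that add atoms: methyl (triphenylphosphoranylidene)acetate, COC(=O)C=P(c1ccccc1)(c1ccccc1)c1ccccc1
Why: The periodinane oxidises the primary alcohol under neutral conditions and the stabilised ylide traps the epimerisable aldehyde in the same flask, reacting with the aldehyde and not with the hindered ketone to give the E enoate (tandem oxidation–Wittig olefination).

**Step 14**
Reactants: 21 methyl (2E,4S,5S,8R)-5,8-dimethyl-5-(4-methylpent-3-en-1-yl)-4-(3-methylbut-2-en-1-yl)-7-oxodec-2-enoate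
Product: 22 methyl (4R,5S,8R)-5,8-dimethyl-5-(4-methylpent-3-en-1-yl)-4-(3-methylbut-2-en-1-yl)-7-oxodecanoate
Conditions: [(Ph3P)CuH]6 (0.5 equiv), benzene, rt; 1 M HCl
Reagents that add atoms: none
Why: The copper hydride delivers hydride only to the β-carbon of the enoate and leaves the hindered ketone and the trisubstituted alkenes untouched (Stryker conjugate reduction).

**Step 15**
Reactants: 22 methyl (4R,5S,8R)-5,8-dimethyl-5-(4-methylpent-3-en-1-yl)-4-(3-methylbut-2-en-1-yl)-7-oxodecanoate
Product: 23 (2R)-1-[(5R,6R)-2-hydroxy-6-methyl-6-(4-methylpent-3-en-1-yl)-5-(3-methylbut-2-en-1-yl)cyclohex-1-en-1-yl]-2-methylbutan-1-one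
Conditions: LiN(SiMe3)2 (2.2 equiv), THF, −78 → 0 °C; 1 M HCl
Reagents that add atoms: none
Why: LiN(SiMe3)2 removes a proton from the C1 methylene of the ketone and the enolate carbon adds to the C9 ester carbonyl; collapse of the tetrahedral intermediate expels methoxide and the 2-acylcyclohexanone is at once deprotonated to its lithium diketonate. This is an intramolecular Claisen (Dieckmann-type) acylation of a ketone enolate by an ester, a standard route to cyclic 2-acyl ketones. Ring B (C1, C8, C7, C6, C5, C9) closes in a 6-exo-trig mode. No stereocentre is created, since C1 is trigonal in the enol, and C7 and C8 carry no acidic hydrogen. The step needs enolisation at C1 and not at the acyl methine: the methylene is the kinetically preferred site for the bulky amide base, an enolate at the methine could only close an eight-membered ring, an ester enolate can at most give a reversible aldolate, and proton exchange feeds all of these into the one irreversible channel. Formation of the diketonate then removes the acidity of the methine and protects the (R) centre of the side chain.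

**Step 16**
Reactants: 23 (2R)-1-[(5R,6R)-2-hydroxy-6-methyl-6-(4-methylpent-3-en-1-yl)-5-(3-methylbut-2-en-1-yl)cyclohex-1-en-1-yl]-2-methylbutan-1-one
Product: 24 (4R,5S)-2-hydroxy-4-methyl-3-[(2R)-2-methylbutanoyl]-4-(4-methylpent-3-en-1-yl)-5-(3-methylbut-2-en-1-yl)cyclohex-2-ene-1-carbaldehyde (C1 epimers and enol tautomers)
Conditions: LiN(i-Pr)2 (2.4 equiv), THF, −78 → 0 °C; HCO2Et (3 equiv), −78 → 0 °C; 1 M HCl
Reagents that add atoms: ethyl formate, CCOC=O
Why: The second deprotonation of the diketonate should occur at the ring CH2 (C5) and not at the more hindered acyl methine, and the dianion reacts at this more basic carbon with ethyl formate (γ-acylation of a β-diketone dianion, Claisen formylation).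

**Step 17**
Reactants: 24 (4R,5S)-2-hydroxy-4-methyl-3-[(2R)-2-methylbutanoyl]-4-(4-methylpent-3-en-1-yl)-5-(3-methylbut-2-en-1-yl)cyclohex-2-ene-1-carbaldehyde; 25 1-bromo-3-methylbut-2-ene
Product: 26 (1R,4R,5S)-2-hydroxy-4-methyl-3-[(2R)-2-methylbutanoyl]-4-(4-methylpent-3-en-1-yl)-1,5-bis(3-methylbut-2-en-1-yl)cyclohex-2-ene-1-carbaldehyde
Conditions: 25 (1.2 equiv), K2CO3 (1.2 equiv), MeCN, 0 °C → rt
Reagents that add atoms: none
Why: The formyl ketone site (C5) is the most acidic and its enolate is C-alkylated by the allylic bromide, while C1 is shielded by the quaternary C8; axial attack on the face opposite the C7 prenyl group should place the new prenyl group trans to it and so set the C5 quaternary centre (alkylation of a hydroxymethylene ketone).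

**Step 18**
Reactants: 26 (1R,4R,5S)-2-hydroxy-4-methyl-3-[(2R)-2-methylbutanoyl]-4-(4-methylpent-3-en-1-yl)-1,5-bis(3-methylbut-2-en-1-yl)cyclohex-2-ene-1-carbaldehyde; 27 ethoxyacetylene
Product: 28 (2R)-1-[(3S,5S,6R)-3-(3-ethoxy-1-hydroxyprop-2-yn-1-yl)-2-hydroxy-6-methyl-6-(4-methylpent-3-en-1-yl)-3,5-bis(3-methylbut-2-en-1-yl)cyclohex-1-en-1-yl]-2-methylbutan-1-one (carbinol epimers)
Conditions: 27 (3 equiv), n-BuLi (2.8 equiv), THF, −78 °C; then 26, −78 °C; sat. aq. NH4Cl
Reagents that add atoms: none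
Why: The first equivalent of lithium ethoxyacetylide deprotonates the enol and so masks both ketones as the diketonate, and a further equivalent adds to the non-enolisable aldehyde; the new carbinol centre is removed in the next step (1,2-addition of a lithium acetylide).

**Step 19**
Reactants: 28 (2R)-1-[(3S,5S,6R)-3-(3-ethoxy-1-hydroxyprop-2-yn-1-yl)-2-hydroxy-6-methyl-6-(4-methylpent-3-en-1-yl)-3,5-bis(3-methylbut-2-en-1-yl)cyclohex-1-en-1-yl]-2-methylbutan-1-one
Product: 29 (2R)-1-[(3R,5S,6R)-3-(3-ethoxyprop-2-ynoyl)-2-hydroxy-6-methyl-6-(4-methylpent-3-en-1-yl)-3,5-bis(3-methylbut-2-en-1-yl)cyclohex-1-en-1-yl]-2-methylbutan-1-one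
Conditions: MnO2 (activated, 20 equiv), CH2Cl2, rt
Reagents that add atoms: none
Why: Activated MnO2 oxidises the propargylic alcohol selectively under neutral, non-nucleophilic conditions that should leave the ynol ether, the hydrogen-bonded enol and the alkenes intact.

**Step 20**
Reactants: 29 (2R)-1-[(3R,5S,6R)-3-(3-ethoxyprop-2-ynoyl)-2-hydroxy-6-methyl-6-(4-methylpent-3-en-1-yl)-3,5-bis(3-methylbut-2-en-1-yl)cyclohex-1-en-1-yl]-2-methylbutan-1-one
Product: 31 (1R,5S,7S,8R)-2-ethoxy-8-methyl-1-[(2R)-2-methylbutanoyl]-8-(4-methylpent-3-en-1-yl)-5,7-bis(3-methylbut-2-en-1-yl)bicyclo[3.3.1]non-2-ene-4,9-dione, via silyl enol ether 30 (not isolated)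
Conditions: N-(tert-butyldimethylsilyl)-N-methyltrifluoroacetamide (1.5 equiv), CH2Cl2, rt; then Ph3PAuNTf2 (5 mol%), t-BuOH (1.5 equiv), 4 Å molecular sieves, CH2Cl2, rt
Reagents that add atoms: N-(tert-butyldimethylsilyl)-N-methyltrifluoroacetamide, CN(C(=O)C(F)(F)F)[Si](C)(C)C(C)(C)C (silyl group of 30 only)
Why: Proposed new method: the C9 enol oxygen is first capped as its silyl ether (the endocyclic isomer is favoured because an exocyclic enol ether at C1 would eclipse the quaternary C8), which blocks the chromone-type 6-endo closure through oxygen; monovalent gold then activates the push-pull alkyne as a ketene-oxonium species that is electrophilic only at C2, the silyl enol ether carbon C1 attacks C2 anti to gold in a 6-endo-dig mode with the C5–C4 bond axial (ring A: C1, C2, C3, C4, C5, C9), tert-butanol takes up the silyl group and protonates the vinyl–gold bond at C3, and the configuration at C1 is fixed by the tether from C5; the closest known reactions are the gold-catalysed 6-endo-dig carbocyclisation of cyclohexanone silyl enol ethers onto pendant alkynes, which gives bicyclo[3.3.1]nonenones with a bridgehead ketone, and the gold Conia-ene reaction of 1,3-dicarbonyl compounds.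

**Step 21**
Reactants: 31 (1R,5S,7S,8R)-2-ethoxy-8-methyl-1-[(2R)-2-methylbutanoyl]-8-(4-methylpent-3-en-1-yl)-5,7-bis(3-methylbut-2-en-1-yl)bicyclo[3.3.1]non-2-ene-4,9-dione
Product: 32 (1S,5S,7S,8R)-4-hydroxy-8-methyl-1-[(2R)-2-methylbutanoyl]-8-(4-methylpent-3-en-1-yl)-5,7-bis(3-methylbut-2-en-1-yl)bicyclo[3.3.1]non-3-ene-2,9-dione
Conditions: 1 M HCl, THF, 40 °C
Reagents that add atoms: water, O
Why: Dilute acid hydrolyses the vinylogous ester by addition of water at C2 and loss of ethanol, giving the enolised 2,4-dione without the basic conditions that could epimerise the acyl side chain or cleave the C1 tricarbonyl unit (vinylogous ester hydrolysis).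

**Compound list**
1 | (R)-epichlorohydrin | ClC[C@H]1CO1 | starting material
2 | diethyl malonate | CCOC(=O)CC(=O)OCC | starting material
3 | ethyl (1S,5R)-2-oxo-3-oxabicyclo[3.1.0]hexane-1-carboxylate | CCOC(=O)[C@]12C[C@H]1COC2=O | intermediate
4 | 2-methylprop-1-enylmagnesium bromide | CC(C)=C[Mg]Br | starting material
5 | ethyl (4R)-4-(3-methylbut-2-en-1-yl)-2-oxotetrahydrofuran-3-carboxylate (C3 epimers) | CCOC(=O)C1[C@@H](CC=C(C)C)COC1=O | intermediate
6 | (4R)-4-(3-methylbut-2-en-1-yl)dihydrofuran-2(3H)-one | O=C1C[C@@H](CC=C(C)C)CO1 | intermediate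
7 | (3R,4R)-3-methyl-4-(3-methylbut-2-en-1-yl)dihydrofuran-2(3H)-one (trans) | O=C1[C@H](C)[C@@H](CC=C(C)C)CO1 | intermediate
8 | 5-bromo-2-methylpent-2-ene | CC(C)=CCCBr | starting material
9 | 5-iodo-2-methylpent-2-ene | CC(C)=CCCI | intermediate
10 | (3R,4R)-3-methyl-3-(4-methylpent-3-en-1-yl)-4-(3-methylbut-2-en-1-yl)dihydrofuran-2(3H)-one (methyl cis to prenyl) | O=C1[C@](C)(CCC=C(C)C)[C@@H](CC=C(C)C)CO1 | intermediate
11 | (2R,3R)-2-methyl-2-(4-methylpent-3-en-1-yl)-3-(3-methylbut-2-en-1-yl)butane-1,4-diol | OC[C@H](CC=C(C)C)[C@@](C)(CCC=C(C)C)CO | intermediate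
12 | (2R,3R)-4-[(tert-butyldiphenylsilyl)oxy]-2-methyl-2-(4-methylpent-3-en-1-yl)-3-(3-methylbut-2-en-1-yl)butan-1-ol | CC(C)(C)[Si](c1ccccc1)(c1ccccc1)OC[C@H](CC=C(C)C)[C@@](C)(CCC=C(C)C)CO | intermediate
13 | tert-butyl{[(2R,3R)-3-(iodomethyl)-3,7-dimethyl-2-(3-methylbut-2-en-1-yl)oct-6-en-1-yl]oxy}diphenylsilane | CC(C)(C)[Si](c1ccccc1)(c1ccccc1)OC[C@H](CC=C(C)C)[C@@](C)(CCC=C(C)C)CI | intermediate
14 | (R)-2-methylbutanoic acid | CC[C@@H](C)C(=O)O | starting material
15 | (R)-1-(1H-imidazol-1-yl)-2-methylbutan-1-one (acyl imidazolide) | CC[C@@H](C)C(=O)n1ccnc1 | intermediate (not isolated)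
16 | (R)-N-methoxy-N,2-dimethylbutanamide | CC[C@@H](C)C(=O)N(C)OC | intermediate
17 | {(2R,3R)-4-[(tert-butyldiphenylsilyl)oxy]-2-methyl-2-(4-methylpent-3-en-1-yl)-3-(3-methylbut-2-en-1-yl)butyl}lithium | CC(C)(C)[Si](c1ccccc1)(c1ccccc1)OC[C@H](CC=C(C)C)[C@@](C)(CCC=C(C)C)C[Li] | intermediate (not isolated)
18 | (3R,6S,7R)-8-[(tert-butyldiphenylsilyl)oxy]-3,6-dimethyl-6-(4-methylpent-3-en-1-yl)-7-(3-methylbut-2-en-1-yl)octan-4-one | CC(C)(C)[Si](c1ccccc1)(c1ccccc1)OC[C@H](CC=C(C)C)[C@@](C)(CCC=C(C)C)CC(=O)[C@H](C)CC | intermediate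
19 | (3R,6S,7R)-8-hydroxy-3,6-dimethyl-6-(4-methylpent-3-en-1-yl)-7-(3-methylbut-2-en-1-yl)octan-4-one | OC[C@H](CC=C(C)C)[C@@](C)(CCC=C(C)C)CC(=O)[C@H](C)CC | intermediate
20 | (2R,3S,6R)-3,6-dimethyl-3-(4-methylpent-3-en-1-yl)-2-(3-methylbut-2-en-1-yl)-5-oxooctanal | O=C[C@H](CC=C(C)C)[C@@](C)(CCC=C(C)C)CC(=O)[C@H](C)CC | intermediate (not isolated)
21 | methyl (2E,4S,5S,8R)-5,8-dimethyl-5-(4-methylpent-3-en-1-yl)-4-(3-methylbut-2-en-1-yl)-7-oxodec-2-enoate | COC(=O)/C=C/[C@H](CC=C(C)C)[C@@](C)(CCC=C(C)C)CC(=O)[C@H](C)CC | intermediate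
22 | methyl (4R,5S,8R)-5,8-dimethyl-5-(4-methylpent-3-en-1-yl)-4-(3-methylbut-2-en-1-yl)-7-oxodecanoate (open-chain keto ester) | COC(=O)CC[C@H](CC=C(C)C)[C@@](C)(CCC=C(C)C)CC(=O)[C@H](C)CC | intermediate
23 | (2R)-1-[(5R,6R)-2-hydroxy-6-methyl-6-(4-methylpent-3-en-1-yl)-5-(3-methylbut-2-en-1-yl)cyclohex-1-en-1-yl]-2-methylbutan-1-one (ring B 2-acylcyclohexanone, C9 enol) | CC[C@@H](C)C(=O)C1=C(O)CC[C@H](CC=C(C)C)[C@@]1(C)CCC=C(C)C | intermediate
24 | (4R,5S)-2-hydroxy-4-methyl-3-[(2R)-2-methylbutanoyl]-4-(4-methylpent-3-en-1-yl)-5-(3-methylbut-2-en-1-yl)cyclohex-2-ene-1-carbaldehyde (C1 epimers and enol tautomers) | CC[C@@H](C)C(=O)C1=C(O)C(C=O)C[C@H](CC=C(C)C)[C@@]1(C)CCC=C(C)C | intermediate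
25 | 1-bromo-3-methylbut-2-ene | CC(C)=CCBr | starting material
26 | (1R,4R,5S)-2-hydroxy-4-methyl-3-[(2R)-2-methylbutanoyl]-4-(4-methylpent-3-en-1-yl)-1,5-bis(3-methylbut-2-en-1-yl)cyclohex-2-ene-1-carbaldehyde (the two prenyl groups trans) | CC[C@@H](C)C(=O)C1=C(O)[C@@](C=O)(CC=C(C)C)C[C@H](CC=C(C)C)[C@@]1(C)CCC=C(C)C | intermediate
27 | ethoxyacetylene | CCOC#C | starting material
28 | (2R)-1-[(3S,5S,6R)-3-(3-ethoxy-1-hydroxyprop-2-yn-1-yl)-2-hydroxy-6-methyl-6-(4-methylpent-3-en-1-yl)-3,5-bis(3-methylbut-2-en-1-yl)cyclohex-1-en-1-yl]-2-methylbutan-1-one (carbinol epimers) | CC[C@@H](C)C(=O)C1=C(O)[C@@](C(O)C#COCC)(CC=C(C)C)C[C@H](CC=C(C)C)[C@@]1(C)CCC=C(C)C | intermediate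
29 | (2R)-1-[(3R,5S,6R)-3-(3-ethoxyprop-2-ynoyl)-2-hydroxy-6-methyl-6-(4-methylpent-3-en-1-yl)-3,5-bis(3-methylbut-2-en-1-yl)cyclohex-1-en-1-yl]-2-methylbutan-1-one | CC[C@@H](C)C(=O)C1=C(O)[C@@](C(=O)C#COCC)(CC=C(C)C)C[C@H](CC=C(C)C)[C@@]1(C)CCC=C(C)C | intermediate
30 | (2R)-1-[(3R,5S,6R)-2-[(tert-butyldimethylsilyl)oxy]-3-(3-ethoxyprop-2-ynoyl)-6-methyl-6-(4-methylpent-3-en-1-yl)-3,5-bis(3-methylbut-2-en-1-yl)cyclohex-1-en-1-yl]-2-methylbutan-1-one | CC[C@@H](C)C(=O)C1=C(O[Si](C)(C)C(C)(C)C)[C@@](C(=O)C#COCC)(CC=C(C)C)C[C@H](CC=C(C)C)[C@@]1(C)CCC=C(C)C | intermediate (not isolated)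
31 | (1R,5S,7S,8R)-2-ethoxy-8-methyl-1-[(2R)-2-methylbutanoyl]-8-(4-methylpent-3-en-1-yl)-5,7-bis(3-methylbut-2-en-1-yl)bicyclo[3.3.1]non-2-ene-4,9-dione | CC[C@@H](C)C(=O)[C@]12C(OCC)=CC(=O)[C@](CC=C(C)C)(C[C@H](CC=C(C)C)[C@@]1(C)CCC=C(C)C)C2=O | intermediate
32 | (1S,5S,7S,8R)-4-hydroxy-8-methyl-1-[(2R)-2-methylbutanoyl]-8-(4-methylpent-3-en-1-yl)-5,7-bis(3-methylbut-2-en-1-yl)bicyclo[3.3.1]non-3-ene-2,9-dione (CNP0268336.1) | CC[C@@H](C)C(=O)[C@]12C(=O)C=C(O)[C@](CC=C(C)C)(C[C@H](CC=C(C)C)[C@@]1(C)CCC=C(C)C)C2=O | target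

**Step count**
Total: 21 steps. Longest linear sequence: 19 steps (steps 1–4, 6–9 and 11–21; steps 5 and 10 prepare side reagents).

**Steps most likely to fail**

1. Step 20 (carries the new-method label). The closure may go through oxygen instead of carbon if the silyl cap is lost, giving a fused pyranone by 6-endo attack of the C9 oxygen. The gold-activated ynol ether may also be hydrated by traces of water. Ring B may fail to reach the boat-like conformation in which the C5–C4 bond is axial beside the cis C7 prenyl group. The fallback uses only established reactions and makes the C1–C2 bond by a Michael addition in which attack through oxygen is reversible. It sets out from 26: vinylmagnesium bromide (excess, the first equivalent being consumed by the enol) should add to the aldehyde to give the allylic alcohol F1, which MnO2 should oxidise to the vinyl ketone F2. A catalytic amine base (DBU, MeCN) should then bring about intramolecular Michael addition of C1 to the enone terminus and give the saturated bicyclic triketone F3. Dehydrogenation with IBX in DMSO should give the ring A enone F4, nucleophilic epoxidation (t-BuOOH, DBU) the epoxy ketone F5, and isomerisation of the epoxy ketone with Pd(PPh3)4 (zerovalent palladium) and dppe the β-diketone, which is the point where the route is rejoined at 32.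

2. Step 15 (key step). Enolisation may occur at the acyl methine with erosion of the (R) centre, or the substrate may stall as the bis-enolate or as the aldolate formed by the ester enolate and the ketone. The fallback keeps the same C1–C9 bond but replaces the strong-base Claisen by soft enolisation and an activated ester. It sets out from 22: Me3SnOH (1,2-dichloroethane, 80 °C) should give the keto acid F6, and pentafluorophenol with a carbodiimide the pentafluorophenyl ester F7. MgBr2·OEt2 and i-Pr2NEt in CH2Cl2 should then enolise the ketone through its magnesium chelate and acylate C1 intramolecularly, returning to the route at 23.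

3. Step 17. The hydroxymethylene enolate may be alkylated on oxygen, the formyl group may be lost by retro-Claisen cleavage, or the facial selectivity at C5 may be poor. The fallback replaces the SN2 alkylation by a palladium π-allyl recombination in which O-allylated material is returned to the catalytic cycle. It sets out from 24: 3-methylbut-2-en-1-yl chloroformate and pyridine should give the enol carbonate F8, and Pd(PPh3)4 (zerovalent palladium) in THF should ionise it, release CO2 and join the bulky π-prenyl electrophile to C5 at its unsubstituted end on the less hindered face, returning to the route at 26.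

**Further compounds**
F1 | step 20 | (2R)-1-[(5S,6R)-2-hydroxy-3-(1-hydroxyprop-2-en-1-yl)-6-methyl-6-(4-methylpent-3-en-1-yl)-3,5-bis(3-methylbut-2-en-1-yl)cyclohex-1-en-1-yl]-2-methylbutan-1-one (ring configuration as in 26, carbinol epimers) | CC[C@@H](C)C(=O)C1=C(O)[C@@](C(O)C=C)(CC=C(C)C)C[C@H](CC=C(C)C)[C@@]1(C)CCC=C(C)C
F2 | step 20 | (2R)-1-[(5S,6R)-3-acryloyl-2-hydroxy-6-methyl-6-(4-methylpent-3-en-1-yl)-3,5-bis(3-methylbut-2-en-1-yl)cyclohex-1-en-1-yl]-2-methylbutan-1-one (ring configuration as in 26) | CC[C@@H](C)C(=O)C1=C(O)[C@@](C(=O)C=C)(CC=C(C)C)C[C@H](CC=C(C)C)[C@@]1(C)CCC=C(C)C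
F3 | step 20 | 8-methyl-1-[(2R)-2-methylbutanoyl]-8-(4-methylpent-3-en-1-yl)-5,7-bis(3-methylbut-2-en-1-yl)bicyclo[3.3.1]nonane-4,9-dione (ring configuration as in 32) | CC[C@@H](C)C(=O)[C@]12CCC(=O)[C@](CC=C(C)C)(C[C@H](CC=C(C)C)[C@@]1(C)CCC=C(C)C)C2=O
F4 | step 20 | 8-methyl-1-[(2R)-2-methylbutanoyl]-8-(4-methylpent-3-en-1-yl)-5,7-bis(3-methylbut-2-en-1-yl)bicyclo[3.3.1]non-2-ene-4,9-dione (ring configuration as in 32) | CC[C@@H](C)C(=O)[C@]12C=CC(=O)[C@](CC=C(C)C)(C[C@H](CC=C(C)C)[C@@]1(C)CCC=C(C)C)C2=O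
F5 | step 20 | 2,3-epoxy-8-methyl-1-[(2R)-2-methylbutanoyl]-8-(4-methylpent-3-en-1-yl)-5,7-bis(3-methylbut-2-en-1-yl)bicyclo[3.3.1]nonane-4,9-dione (epoxide epimers) | CC[C@@H](C)C(=O)[C@]12C3OC3C(=O)[C@](CC=C(C)C)(C[C@H](CC=C(C)C)[C@@]1(C)CCC=C(C)C)C2=O
F6 | step 15 | (4R,5S,8R)-5,8-dimethyl-5-(4-methylpent-3-en-1-yl)-4-(3-methylbut-2-en-1-yl)-7-oxodecanoic acid | OC(=O)CC[C@H](CC=C(C)C)[C@@](C)(CCC=C(C)C)CC(=O)[C@H](C)CC
F7 | step 15 | pentafluorophenyl (4R,5S,8R)-5,8-dimethyl-5-(4-methylpent-3-en-1-yl)-4-(3-methylbut-2-en-1-yl)-7-oxodecanoate | O=C(Oc1c(F)c(F)c(F)c(F)c1F)CC[C@H](CC=C(C)C)[C@@](C)(CCC=C(C)C)CC(=O)[C@H](C)CC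
F8 | step 17 | {(4R,5S)-2-hydroxy-4-methyl-3-[(2R)-2-methylbutanoyl]-4-(4-methylpent-3-en-1-yl)-5-(3-methylbut-2-en-1-yl)cyclohex-2-en-1-ylidene}methyl 3-methylbut-2-en-1-yl carbonate | CC[C@@H](C)C(=O)C1=C(O)C(=COC(=O)OCC=C(C)C)C[C@H](CC=C(C)C)[C@@]1(C)CCC=C(C)C
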